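## Retrosynthetic overview

1. Target 24 ⇐ BCl3 O‑demethylation and (NH4)2Ce(NO3)6 oxidation of a 1,4,5‑trimethoxynaphthalene (masked 7‑methyljuglone) that already carries the chromone‑5‑carboxylic acid.
2. Chromone acid ⇐ carbonylation of a 5‑triflate; the pyranone ring is closed from an o‑hydroxyacetophenone (enaminone route), whose acetyl group comes from directed lithiation between two isopropoxy groups.
3. Key C–C bond (quinone C2–aryl) ⇐ acid‑promoted Michael (conjugate Friedel–Crafts) addition of 3,5‑diisopropoxytoluene 8 to 3‑chloro‑7‑methyljuglone 6; the chlorine blocks C3 and is later hydrogenolysed, and the quinone is masked by O‑methylation of the 5‑OH followed by reductive methylation.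
4. 6 ⇐ Diels–Alder/aromatisation of 2,6‑dichlorobenzoquinone with the vinylketene acetal of methyl 3‑methylbut‑2‑enoate; 8 ⇐ orcinol.
5. Ring order: juglone benzenoid ring (Diels–Alder) → biaryl bond → pyranone ring of the chromone → quinone unmasked last.

Assumption: the target SMILES has no stereocentre and no stereodescriptor, and the quinone–chromone axis is taken as not configurationally fixed, so the compound is made as drawn (hindered‑axis intermediates are racemic).

## Route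

Step 1
Reactants: 1 methyl 3-methylbut-2-enoate
Product: 3 [(1-methoxy-3-methylbuta-1,3-dien-1-yl)oxy]trimethylsilane, via lithium dienolate 2 (not isolated)
Conditions: LiN(i-Pr)2, THF, –78 °C; then Me3SiCl, –78 °C → rt; distil
Reagents that add atoms: chlorotrimethylsilane, C[Si](C)(C)Cl
Why: γ‑Deprotonation of the unsaturated ester gives the cross‑conjugated dienolate, which is O‑silylated (silyl ketene acetal formation) to the vinylketene acetal; no stereocentre is formed.

Step 2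
Reactants: 3 [(1-methoxy-3-methylbuta-1,3-dien-1-yl)oxy]trimethylsilane; 4 2,6-dichlorocyclohexa-2,5-diene-1,4-dione (2,6-dichloro-1,4-benzoquinone)
Product: 6 3-chloro-5-hydroxy-7-methylnaphthalene-1,4-dione, via Diels–Alder adduct 5 (not isolated)
Conditions: CH2Cl2, –40 °C → rt; then moist SiO2, rt
Reagents that add atoms: none
Why: In this Diels–Alder reaction the nucleophilic CH2 terminus of the diene bonds to the unsubstituted carbon of the chloro‑enone, and loss of HCl, MeOH and the silyl group aromatises the new ring, which puts OH at C5, CH3 at C7 and leaves Cl at C3; the stereocentres of racemic cis‑adduct 5 are destroyed.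

Step 3
Reactants: 7 5-methylbenzene-1,3-diol (orcinol)
Product: 8 1-methyl-3,5-di(propan-2-yloxy)benzene
Conditions: 2-bromopropane, K2CO3, DMF, 70 °C
Reagents that add atoms: 2-bromopropane, CC(C)Br
Why: Double Williamson ether synthesis on a cheap resorcinol gives ethers that survive acid and organolithium reagents but are later cleaved by BCl3 in the presence of methyl ethers.

Step 4
Reactants: 6 3-chloro-5-hydroxy-7-methylnaphthalene-1,4-dione; 8 1-methyl-3,5-di(propan-2-yloxy)benzene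
Product: 10 3-chloro-5-hydroxy-7-methyl-2-[6-methyl-2,4-di(propan-2-yloxy)phenyl]naphthalene-1,4-dione, via chlorohydroquinone 9 (not isolated)
Conditions: CF3CO2H/CH2Cl2 (1:4), 0 °C → rt (6 in slight excess); aqueous work-up; then Ag2O, MgSO4, CH2Cl2, rt
Reagents that add atoms: none
Why: Michael‑type (conjugate Friedel–Crafts) addition of the arene, through its carbon between CH3 and O‑i‑Pr (ortho to one ether oxygen and para to the other), to C2 of the quinone, which is the only unsubstituted quinone carbon and the β‑carbon of the hydrogen‑bonded C4 enone, followed by Ag2O oxidation that converges the redox mixture on the air‑stable quinone; the new biaryl axis is racemic and no stereocentre is formed.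

Step 5
Reactants: 10 3-chloro-5-hydroxy-7-methyl-2-[6-methyl-2,4-di(propan-2-yloxy)phenyl]naphthalene-1,4-dione
Product: 11 3-chloro-5-methoxy-7-methyl-2-[6-methyl-2,4-di(propan-2-yloxy)phenyl]naphthalene-1,4-dione
Conditions: MeI, Ag2O, CH2Cl2, rt, dark
Reagents that add atoms: iodomethane, CI
Why: Ag2O‑mediated O‑methylation (Purdie methylation) caps the chelated peri‑hydroxyl under neutral, non‑nucleophilic conditions that leave the chloroquinone untouched, as is standard for juglones.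

Step 6
Reactants: 11 3-chloro-5-methoxy-7-methyl-2-[6-methyl-2,4-di(propan-2-yloxy)phenyl]naphthalene-1,4-dione
Product: 13 3-chloro-1,4,5-trimethoxy-7-methyl-2-[6-methyl-2,4-di(propan-2-yloxy)phenyl]naphthalene, via methoxyhydroquinone 12 (not isolated)
Conditions: Na2S2O4, Bu4NBr, THF/H2O, rt, N2; then KOH (aq), Me2SO4, rt
Reagents that add atoms: dimethyl sulfate, COS(=O)(=O)OC
Why: Reductive methylation (dithionite reduction, then phase‑transfer Williamson O‑methylation of the two hydroquinone oxygens) masks the quinone as a base‑, organolithium‑ and palladium‑stable trimethoxynaphthalene.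

Step 7
Reactants: 13 3-chloro-1,4,5-trimethoxy-7-methyl-2-[6-methyl-2,4-di(propan-2-yloxy)phenyl]naphthalene
Product: 14 1,4,5-trimethoxy-7-methyl-2-[6-methyl-2,4-di(propan-2-yloxy)phenyl]naphthalene
Conditions: H2 (1 atm), Pd/C (10%), Et3N, MeOH/THF, rt
Reagents that add atoms: none
Why: Amine‑promoted catalytic hydrogenolysis (hydrodechlorination) removes the blocking chlorine while alkyl aryl ethers and the arene rings are untouched.

Step 8
Reactants: 14 1,4,5-trimethoxy-7-methyl-2-[6-methyl-2,4-di(propan-2-yloxy)phenyl]naphthalene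
Product: 16 1-[4-methyl-2,6-di(propan-2-yloxy)-3-(1,4,5-trimethoxy-7-methylnaphthalen-2-yl)phenyl]ethanone, via aryllithium 15 (not isolated)
Conditions: n-BuLi, TMEDA, THF, 0 °C → rt; then MeC(O)N(OMe)Me, –78 °C → rt; dilute HCl work-up
Reagents that add atoms: N-methoxy-N-methylacetamide, CC(=O)N(C)OC
Why: Directed ortho‑metalation takes place at the only C–H flanked by two alkoxy groups (doubly activated, while every naphthalene C–H has at most one neighbouring methoxy group), and the Weinreb ketone synthesis stops cleanly at the methyl ketone.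

Step 9
Reactants: 16 1-[4-methyl-2,6-di(propan-2-yloxy)-3-(1,4,5-trimethoxy-7-methylnaphthalen-2-yl)phenyl]ethanone
Product: 17 1-[2,6-dihydroxy-4-methyl-3-(1,4,5-trimethoxy-7-methylnaphthalen-2-yl)phenyl]ethanone
Conditions: BCl3 (3 equiv), CH2Cl2, –78 → 0 °C; H2O work-up
Reagents that add atoms: none
Why: Lewis‑acid ether cleavage by BCl3 removes the secondary isopropyl groups, helped by chelation to the ortho acetyl group, and at or below 0 °C leaves the three naphthyl methyl ethers intact.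

Step 10
Reactants: 17 1-[2,6-dihydroxy-4-methyl-3-(1,4,5-trimethoxy-7-methylnaphthalen-2-yl)phenyl]ethanone
Product: 18 2-acetyl-3-hydroxy-5-methyl-4-(1,4,5-trimethoxy-7-methylnaphthalen-2-yl)phenyl trifluoromethanesulfonate
Conditions: PhN(SO2CF3)2 (1.05 equiv), Et3N, CH2Cl2, –20 → 0 °C
Reagents that add atoms: N-phenylbis(trifluoromethanesulfonimide), O=S(=O)(N(c1ccccc1)S(=O)(=O)C(F)(F)F)C(F)(F)F
Why: Sterically controlled mono‑O‑sulfonylation: the bulky triflimide reacts at the phenol flanked by H and acetyl and not at the one wedged between acetyl and the perpendicular naphthyl group, and the remaining OH is deactivated by hydrogen bonding to the ketone.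

Step 11
Reactants: 18 2-acetyl-3-hydroxy-5-methyl-4-(1,4,5-trimethoxy-7-methylnaphthalen-2-yl)phenyl trifluoromethanesulfonate
Product: 20 7-methyl-4-oxo-8-(1,4,5-trimethoxy-7-methylnaphthalen-2-yl)-4H-chromen-5-yl trifluoromethanesulfonate, via enaminone 19 (not isolated)
Conditions: Me2NCH(OMe)2, toluene, 90 °C; then conc. HCl, CH2Cl2, rt
Reagents that add atoms: N,N-dimethylformamide dimethyl acetal, COC(OC)N(C)C
Why: Enaminone condensation at the acetyl CH3 followed by acid‑mediated intramolecular oxa‑Michael addition and loss of dimethylamine (enaminone chromone synthesis) closes the 2,3‑unsubstituted pyranone ring on the only free phenol, so the naphthyl group ends at C8 and the triflate at C5.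

Step 12
Reactants: 20 7-methyl-4-oxo-8-(1,4,5-trimethoxy-7-methylnaphthalen-2-yl)-4H-chromen-5-yl trifluoromethanesulfonate
Product: 21 methyl 7-methyl-4-oxo-8-(1,4,5-trimethoxy-7-methylnaphthalen-2-yl)-4H-chromene-5-carboxylate
Conditions: Pd(OAc)2 (10 mol %), 1,3-bis(diphenylphosphino)propane, CO (1 atm), Et3N, MeOH/DMF, 70 °C
Reagents that add atoms: carbon monoxide, [C-]#[O+]; methanol, CO
Why: Palladium‑catalysed alkoxycarbonylation (oxidative addition of the aryl triflate to zerovalent palladium, CO insertion, methanolysis of the acyl–palladium species) installs the C5 carboxyl carbon without touching the chromone or the methyl ethers.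

Step 13
Reactants: 21 methyl 7-methyl-4-oxo-8-(1,4,5-trimethoxy-7-methylnaphthalen-2-yl)-4H-chromene-5-carboxylate
Product: 22 7-methyl-4-oxo-8-(1,4,5-trimethoxy-7-methylnaphthalen-2-yl)-4H-chromene-5-carboxylic acid
Conditions: 6 M HCl/1,4-dioxane (1:2), 90 °C, N2
Reagents that add atoms: water, O
Why: Acid‑catalysed ester hydrolysis is used because the 2,3‑unsubstituted chromone is opened by hydroxide but is stable to acid, and it is done before the acid‑ and nucleophile‑sensitive quinone is unveiled.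

Step 14
Reactants: 22 7-methyl-4-oxo-8-(1,4,5-trimethoxy-7-methylnaphthalen-2-yl)-4H-chromene-5-carboxylic acid
Product: 23 8-(5-methoxy-7-methyl-1,4-dioxo-1,4-dihydronaphthalen-2-yl)-7-methyl-4-oxo-4H-chromene-5-carboxylic acid
Conditions: (NH4)2Ce(NO3)6 (2.5 equiv), MeCN/H2O (2:1), 0 °C
Reagents that add atoms: water, O
Why: Oxidative demethylation by tetravalent cerium converts only the para‑dimethoxy ring into the 1,4‑quinone (water supplies the carbonyl oxygens, methanol leaves), while the lone 5‑OMe, the electron‑poor chromone and the acid are inert.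

Step 15
Reactants: 23 8-(5-methoxy-7-methyl-1,4-dioxo-1,4-dihydronaphthalen-2-yl)-7-methyl-4-oxo-4H-chromene-5-carboxylic acid
Product: 24 8-(5-hydroxy-7-methyl-1,4-dioxo-1,4-dihydronaphthalen-2-yl)-7-methyl-4-oxo-4H-chromene-5-carboxylic acid
Conditions: BCl3 (4 equiv), CH2Cl2, –78 → 0 °C; H2O work-up
Reagents that add atoms: none
Why: Chelation‑assisted O‑demethylation by BCl3 cleaves the methyl ether peri to the quinone carbonyl at low temperature and gives the hydrogen‑bonded juglone OH of the target, which has no stereocentre.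

## Compound list

1 | methyl 3-methylbut-2-enoate | COC(=O)C=C(C)C | starting material
2 | lithium 1-methoxy-3-methylbuta-1,3-dien-1-olate | [Li]OC(OC)=CC(C)=C | intermediate
3 | [(1-methoxy-3-methylbuta-1,3-dien-1-yl)oxy]trimethylsilane | COC(=CC(C)=C)O[Si](C)(C)C | intermediate
4 | 2,6-dichlorocyclohexa-2,5-diene-1,4-dione | O=C1C=C(Cl)C(=O)C(Cl)=C1 | starting material
5 | 3,4a-dichloro-5-methoxy-7-methyl-5-(trimethylsilyloxy)-4a,5,8,8a-tetrahydronaphthalene-1,4-dione (racemic, cis-fused) | O=C1C(Cl)=CC(=O)C2CC(C)=CC(OC)(O[Si](C)(C)C)C12Cl | intermediate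
6 | 3-chloro-5-hydroxy-7-methylnaphthalene-1,4-dione | Cc1cc(O)c2C(=O)C(Cl)=CC(=O)c2c1 | intermediate
7 | 5-methylbenzene-1,3-diol | Cc1cc(O)cc(O)c1 | starting material
8 | 1-methyl-3,5-di(propan-2-yloxy)benzene | Cc1cc(OC(C)C)cc(OC(C)C)c1 | intermediate
9 | 3-chloro-7-methyl-2-[6-methyl-2,4-di(propan-2-yloxy)phenyl]naphthalene-1,4,5-triol | Cc1cc(O)c2c(O)c(Cl)c(-c3c(C)cc(OC(C)C)cc3OC(C)C)c(O)c2c1 | intermediate
10 | 3-chloro-5-hydroxy-7-methyl-2-[6-methyl-2,4-di(propan-2-yloxy)phenyl]naphthalene-1,4-dione | Cc1cc(O)c2C(=O)C(Cl)=C(c3c(C)cc(OC(C)C)cc3OC(C)C)C(=O)c2c1 | intermediate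
11 | 3-chloro-5-methoxy-7-methyl-2-[6-methyl-2,4-di(propan-2-yloxy)phenyl]naphthalene-1,4-dione | Cc1cc(OC)c2C(=O)C(Cl)=C(c3c(C)cc(OC(C)C)cc3OC(C)C)C(=O)c2c1 | intermediate
12 | 3-chloro-5-methoxy-7-methyl-2-[6-methyl-2,4-di(propan-2-yloxy)phenyl]naphthalene-1,4-diol | Cc1cc(OC)c2c(O)c(Cl)c(-c3c(C)cc(OC(C)C)cc3OC(C)C)c(O)c2c1 | intermediate
13 | 3-chloro-1,4,5-trimethoxy-7-methyl-2-[6-methyl-2,4-di(propan-2-yloxy)phenyl]naphthalene | Cc1cc(OC)c2c(OC)c(Cl)c(-c3c(C)cc(OC(C)C)cc3OC(C)C)c(OC)c2c1 | intermediate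
14 | 1,4,5-trimethoxy-7-methyl-2-[6-methyl-2,4-di(propan-2-yloxy)phenyl]naphthalene | Cc1cc(OC)c2c(OC)cc(-c3c(C)cc(OC(C)C)cc3OC(C)C)c(OC)c2c1 | intermediate
15 | [4-methyl-2,6-di(propan-2-yloxy)-3-(1,4,5-trimethoxy-7-methylnaphthalen-2-yl)phenyl]lithium | Cc1cc(OC)c2c(OC)cc(-c3c(C)cc(OC(C)C)c([Li])c3OC(C)C)c(OC)c2c1 | intermediate
16 | 1-[4-methyl-2,6-di(propan-2-yloxy)-3-(1,4,5-trimethoxy-7-methylnaphthalen-2-yl)phenyl]ethanone | Cc1cc(OC)c2c(OC)cc(-c3c(C)cc(OC(C)C)c(C(C)=O)c3OC(C)C)c(OC)c2c1 | intermediate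
17 | 1-[2,6-dihydroxy-4-methyl-3-(1,4,5-trimethoxy-7-methylnaphthalen-2-yl)phenyl]ethanone | Cc1cc(OC)c2c(OC)cc(-c3c(C)cc(O)c(C(C)=O)c3O)c(OC)c2c1 | intermediate
18 | 2-acetyl-3-hydroxy-5-methyl-4-(1,4,5-trimethoxy-7-methylnaphthalen-2-yl)phenyl trifluoromethanesulfonate | Cc1cc(OC)c2c(OC)cc(-c3c(C)cc(OS(=O)(=O)C(F)(F)F)c(C(C)=O)c3O)c(OC)c2c1 | intermediate
19 | 2-[(E)-3-(dimethylamino)prop-2-enoyl]-3-hydroxy-5-methyl-4-(1,4,5-trimethoxy-7-methylnaphthalen-2-yl)phenyl trifluoromethanesulfonate | Cc1cc(OC)c2c(OC)cc(-c3c(C)cc(OS(=O)(=O)C(F)(F)F)c(C(=O)/C=C/N(C)C)c3O)c(OC)c2c1 | intermediate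
20 | 7-methyl-4-oxo-8-(1,4,5-trimethoxy-7-methylnaphthalen-2-yl)-4H-chromen-5-yl trifluoromethanesulfonate | Cc1cc(OC)c2c(OC)cc(-c3c(C)cc(OS(=O)(=O)C(F)(F)F)c4c(=O)ccoc34)c(OC)c2c1 | intermediate
21 | methyl 7-methyl-4-oxo-8-(1,4,5-trimethoxy-7-methylnaphthalen-2-yl)-4H-chromene-5-carboxylate | Cc1cc(OC)c2c(OC)cc(-c3c(C)cc(C(=O)OC)c4c(=O)ccoc34)c(OC)c2c1 | intermediate
22 | 7-methyl-4-oxo-8-(1,4,5-trimethoxy-7-methylnaphthalen-2-yl)-4H-chromene-5-carboxylic acid | Cc1cc(OC)c2c(OC)cc(-c3c(C)cc(C(=O)O)c4c(=O)ccoc34)c(OC)c2c1 | intermediate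
23 | 8-(5-methoxy-7-methyl-1,4-dioxo-1,4-dihydronaphthalen-2-yl)-7-methyl-4-oxo-4H-chromene-5-carboxylic acid | Cc1cc(OC)c2c(c1)C(=O)C(c1c(C)cc(C(=O)O)c3c(=O)ccoc13)=CC2=O | intermediate
24 | 8-(5-hydroxy-7-methyl-1,4-dioxo-1,4-dihydronaphthalen-2-yl)-7-methyl-4-oxo-4H-chromene-5-carboxylic acid | Cc1cc(O)c2c(c1)C(=O)C(c1c(C)cc(C(=O)O)c3c(=O)ccoc13)=CC2=O | target

## Totals and risks

Total step count: 15. Longest linear sequence: 14 steps (1 → 24 through steps 1, 2 and 4–15; step 3 is the side branch).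

Three steps most likely to fail, each with a fallback:

Step 4 (the conjugate arylation of 6). The arene may add slowly, or attack the chlorine‑bearing carbon with loss of chloride. The fallback reverses the order in which the biaryl bond and the juglone benzenoid ring are made. It sets out from 4 and 8: the same CF3CO2H‑promoted Michael addition is run on the symmetrical and more electrophilic dichlorobenzoquinone 4, whose two free positions are equivalent, and gives 2,6-dichloro-3-[6-methyl-2,4-di(propan-2-yloxy)phenyl]benzene-1,4-diol F1. Ag2O oxidises this to 2,6-dichloro-3-[6-methyl-2,4-di(propan-2-yloxy)phenyl]cyclohexa-2,5-diene-1,4-dione F2. A Diels–Alder reaction of F2 with diene 3 at the remaining unsubstituted C=C(Cl) bond gives 3,4a-dichloro-5-methoxy-7-methyl-2-[6-methyl-2,4-di(propan-2-yloxy)phenyl]-5-(trimethylsilyloxy)-4a,5,8,8a-tetrahydronaphthalene-1,4-dione F3, which aromatises on moist SiO2 and comes back to the route at 10.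

Step 8 (late directed lithiation/acetylation of 14). Lithiation may be slow between the two bulky isopropoxy groups, or may compete at naphthalene positions. The fallback installs the acetyl group before the biaryl bond is made. It sets out from 8: n-BuLi/TMEDA gives [4-methyl-2,6-di(propan-2-yloxy)phenyl]lithium F4, and N-methoxy-N-methylacetamide converts it into 1-[4-methyl-2,6-di(propan-2-yloxy)phenyl]ethanone F5. Michael addition of this less nucleophilic arene to 6 under stronger acid (CF3SO3H cat. in (CF3)2CHOH) gives 1-[3-(3-chloro-1,4,5-trihydroxy-7-methylnaphthalen-2-yl)-4-methyl-2,6-di(propan-2-yloxy)phenyl]ethanone F6, and Ag2O oxidises it to 2-[3-acetyl-6-methyl-2,4-di(propan-2-yloxy)phenyl]-3-chloro-5-hydroxy-7-methylnaphthalene-1,4-dione F7. MeI/Ag2O methylates the 5‑OH and gives 2-[3-acetyl-6-methyl-2,4-di(propan-2-yloxy)phenyl]-3-chloro-5-methoxy-7-methylnaphthalene-1,4-dione F8. Na2S2O4 reduces this in the flask to 1-[3-(3-chloro-1,4-dihydroxy-5-methoxy-7-methylnaphthalen-2-yl)-4-methyl-2,6-di(propan-2-yloxy)phenyl]ethanone F9, and KOH/Me2SO4 methylates it to 1-[3-(3-chloro-1,4,5-trimethoxy-7-methylnaphthalen-2-yl)-4-methyl-2,6-di(propan-2-yloxy)phenyl]ethanone F10. Hydrogenolysis (H2, Pd/C, Et3N) then comes back to the route at 16.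

Step 10 (selective mono‑triflation of 17). The two phenols may not be distinguished well enough. The fallback moves the differentiation from O‑sulfonylation to the oxidative addition step. It sets out from 17: (CF3SO2)2O/pyridine gives 2-acetyl-5-methyl-4-(1,4,5-trimethoxy-7-methylnaphthalen-2-yl)-1,3-phenylene bis(trifluoromethanesulfonate) F11. Pd(OAc)2/1,3-bis(diphenylphosphino)propane/CO/MeOH/Et3N then carbonylates only the triflate next to H, because zerovalent palladium does not insert into the di‑ortho‑substituted one, and gives methyl 2-acetyl-5-methyl-4-(1,4,5-trimethoxy-7-methylnaphthalen-2-yl)-3-(trifluoromethylsulfonyloxy)benzoate F12. Bu4NF in THF cleaves the remaining triflate to methyl 2-acetyl-3-hydroxy-5-methyl-4-(1,4,5-trimethoxy-7-methylnaphthalen-2-yl)benzoate F13. Me2NCH(OMe)2 gives methyl 2-[(E)-3-(dimethylamino)prop-2-enoyl]-3-hydroxy-5-methyl-4-(1,4,5-trimethoxy-7-methylnaphthalen-2-yl)benzoate F14, and conc. HCl closes the pyranone ring and comes back to the route at 21.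

## Further compounds

F1 | step 4 | 2,6-dichloro-3-[6-methyl-2,4-di(propan-2-yloxy)phenyl]benzene-1,4-diol | Oc1c(Cl)cc(O)c(-c2c(C)cc(OC(C)C)cc2OC(C)C)c1Cl
F2 | step 4 | 2,6-dichloro-3-[6-methyl-2,4-di(propan-2-yloxy)phenyl]cyclohexa-2,5-diene-1,4-dione | O=C1C(Cl)=CC(=O)C(c2c(C)cc(OC(C)C)cc2OC(C)C)=C1Cl
F3 | step 4 | 3,4a-dichloro-5-methoxy-7-methyl-2-[6-methyl-2,4-di(propan-2-yloxy)phenyl]-5-(trimethylsilyloxy)-4a,5,8,8a-tetrahydronaphthalene-1,4-dione | O=C1C(Cl)=C(c3c(C)cc(OC(C)C)cc3OC(C)C)C(=O)C2CC(C)=CC(OC)(O[Si](C)(C)C)C12Cl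
F4 | step 8 | [4-methyl-2,6-di(propan-2-yloxy)phenyl]lithium | [Li]c1c(OC(C)C)cc(C)cc1OC(C)C
F5 | step 8 | 1-[4-methyl-2,6-di(propan-2-yloxy)phenyl]ethanone | CC(=O)c1c(OC(C)C)cc(C)cc1OC(C)C
F6 | step 8 | 1-[3-(3-chloro-1,4,5-trihydroxy-7-methylnaphthalen-2-yl)-4-methyl-2,6-di(propan-2-yloxy)phenyl]ethanone | Cc1cc(O)c2c(O)c(Cl)c(-c3c(C)cc(OC(C)C)c(C(C)=O)c3OC(C)C)c(O)c2c1
F7 | step 8 | 2-[3-acetyl-6-methyl-2,4-di(propan-2-yloxy)phenyl]-3-chloro-5-hydroxy-7-methylnaphthalene-1,4-dione | Cc1cc(O)c2C(=O)C(Cl)=C(c3c(C)cc(OC(C)C)c(C(C)=O)c3OC(C)C)C(=O)c2c1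
F8 | step 8 | 2-[3-acetyl-6-methyl-2,4-di(propan-2-yloxy)phenyl]-3-chloro-5-methoxy-7-methylnaphthalene-1,4-dione | Cc1cc(OC)c2C(=O)C(Cl)=C(c3c(C)cc(OC(C)C)c(C(C)=O)c3OC(C)C)C(=O)c2c1
F9 | step 8 | 1-[3-(3-chloro-1,4-dihydroxy-5-methoxy-7-methylnaphthalen-2-yl)-4-methyl-2,6-di(propan-2-yloxy)phenyl]ethanone | Cc1cc(OC)c2c(O)c(Cl)c(-c3c(C)cc(OC(C)C)c(C(C)=O)c3OC(C)C)c(O)c2c1
F10 | step 8 | 1-[3-(3-chloro-1,4,5-trimethoxy-7-methylnaphthalen-2-yl)-4-methyl-2,6-di(propan-2-yloxy)phenyl]ethanone | Cc1cc(OC)c2c(OC)c(Cl)c(-c3c(C)cc(OC(C)C)c(C(C)=O)c3OC(C)C)c(OC)c2c1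
F11 | step 10 | 2-acetyl-5-methyl-4-(1,4,5-trimethoxy-7-methylnaphthalen-2-yl)-1,3-phenylene bis(trifluoromethanesulfonate) | Cc1cc(OC)c2c(OC)cc(-c3c(C)cc(OS(=O)(=O)C(F)(F)F)c(C(C)=O)c3OS(=O)(=O)C(F)(F)F)c(OC)c2c1
F12 | step 10 | methyl 2-acetyl-5-methyl-4-(1,4,5-trimethoxy-7-methylnaphthalen-2-yl)-3-(trifluoromethylsulfonyloxy)benzoate | Cc1cc(OC)c2c(OC)cc(-c3c(C)cc(C(=O)OC)c(C(C)=O)c3OS(=O)(=O)C(F)(F)F)c(OC)c2c1
F13 | step 10 | methyl 2-acetyl-3-hydroxy-5-methyl-4-(1,4,5-trimethoxy-7-methylnaphthalen-2-yl)benzoate | Cc1cc(OC)c2c(OC)cc(-c3c(C)cc(C(=O)OC)c(C(C)=O)c3O)c(OC)c2c1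
F14 | step 10 | methyl 2-[(E)-3-(dimethylamino)prop-2-enoyl]-3-hydroxy-5-methyl-4-(1,4,5-trimethoxy-7-methylnaphthalen-2-yl)benzoate | Cc1cc(OC)c2c(OC)cc(-c3c(C)cc(C(=O)OC)c(C(=O)/C=C/N(C)C)c3O)c(OC)c2c1
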